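**Plan**
- Retrosynthesis: the six MOM ethers are removed first, then both aryl–C(=O) bonds to the (R)-2-methylbutanoyl groups are cut, then the C2–C3 bond (with the C1–H bond) of the 6-methylheptane-1,1-diyl bridge. Further back lie the C1=C2 double bond, the two aryl–C1 bonds and the two aryl–prenyl bonds.
- Enabling feature: bridge carbon C1 is a methine carrying benzene rings A and B and a side chain that begins with an unbranched C2H2–C3H2 link. It therefore maps onto a 1,1-diarylethylene (C1=C2) plus a 4-methylpentyl radical (C3–C7 with its methyl branch).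
- Forward order: phloroglucinol is MOM-protected and prenylated; two such rings are joined at C1 through ethyl formate; the carbinol is oxidised and methylenated; radical hydroalkylation attaches the chain; both rings are acylated; the acetals are removed. No ring is formed at any stage.
- Stereochemistry: both (R) centres are bought with (R)-2-methylbutanoic acid and brought in as its Weinreb amide. No step creates a stereocentre.

Key step: step 7

Remark on the chemistry: bridge carbon C1 carries two constitutionally and configurationally identical aryl groups and is therefore not a stereocentre; the single enantiomer is the (R,R) compound, whose only stereocentres are the two α-carbons of the acyl groups.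

**Route**

Step 1
Reactants: 1 phloroglucinol
Product: 2 1,3,5-tris(methoxymethoxy)benzene
Conditions: MOMCl (3.6 equiv), i-Pr2NEt (4.5 equiv), CH2Cl2/DMF, 0 °C → rt
Reagents that add atoms: chloromethyl methyl ether (MOMCl), COCCl
Why: Threefold Williamson-type O-alkylation of the phenols with MOMCl under amine base is standard for phloroglucinol and installs the acetals that later direct every ring metalation.

Step 2
Reactants: 2 1,3,5-tris(methoxymethoxy)benzene; 3 prenyl bromide (1-bromo-3-methylbut-2-ene)
Product: 5 1,3,5-tris(methoxymethoxy)-2-(3-methylbut-2-en-1-yl)benzene, via aryllithium 4 (not isolated)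
Conditions: n-BuLi (1.1 equiv), THF, 0 °C; CuI (20 mol %), 3 (1.2 equiv), −78 °C → rt
Reagents that add atoms: none
Why: Directed ortho-metalation at a CH flanked by two MOM ethers followed by copper-assisted SN2 allylation with prenyl bromide is well established for tris-MOM phloroglucinol, and the threefold symmetry of 2 allows only one product.

Step 3
Reactants: 5 1,3,5-tris(methoxymethoxy)-2-(3-methylbut-2-en-1-yl)benzene (2 equivalents)
Product: 8 bis[2,4,6-tris(methoxymethoxy)-3-(3-methylbut-2-en-1-yl)phenyl]methanol, via aryllithium 6 (not isolated), via aldehyde 7 (not isolated)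
Conditions: n-BuLi (1.05 equiv), THF, 0 °C; HCO2Et (0.48 equiv), −78 °C → rt; H2O quench; chromatography on Et3N-deactivated silica
Reagents that add atoms: ethyl formate, CCOC=O
Why: A second directed ortho-metalation at one of the two equivalent remaining ring CH positions and twofold addition of the aryllithium to ethyl formate (formylation to 7, then addition to it) is the classical synthesis of symmetrical diarylmethanols and, unlike addition to a carbonate, cannot run on to a triarylcarbinol.

Step 4
Reactants: 8 bis[2,4,6-tris(methoxymethoxy)-3-(3-methylbut-2-en-1-yl)phenyl]methanol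
Product: 9 bis[2,4,6-tris(methoxymethoxy)-3-(3-methylbut-2-en-1-yl)phenyl]methanone
Conditions: IBX (1.5 equiv), DMSO/toluene, rt
Reagents that add atoms: none
Why: IBX oxidation of a doubly benzylic secondary alcohol to the benzophenone proceeds under neutral conditions that spare MOM acetals and prenyl alkenes, as used routinely for polyoxygenated benzophenones.

Step 5
Reactants: 9 bis[2,4,6-tris(methoxymethoxy)-3-(3-methylbut-2-en-1-yl)phenyl]methanone
Product: 10 1,1-bis[2,4,6-tris(methoxymethoxy)-3-(3-methylbut-2-en-1-yl)phenyl]ethene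
Conditions: Cp2Ti(CH3)2 (3 equiv), toluene/THF, 70 °C, dark
Reagents that add atoms: dimethyltitanocene Cp2Ti(CH3)2, [CH3-].[CH3-].[Ti+4].c1cc[cH-]c1.c1cc[cH-]c1
Why: Petasis methylenation, in which thermolysis of Cp2Ti(CH3)2 gives Cp2Ti=CH2 that converts C=O into C=CH2 by [2+2] cycloaddition and cycloreversion, is non-basic, works on hindered non-enolisable diaryl ketones and does not touch acetals or trisubstituted alkenes.

Step 6
Reactants: 11 5-methylhexanoic acid
Product: 12 1,3-dioxoisoindolin-2-yl 5-methylhexanoate
Conditions: N-hydroxyphthalimide (1.05 equiv), DIC (1.1 equiv), DMAP (5 mol %), CH2Cl2, rt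
Reagents that add atoms: N-hydroxyphthalimide, ON1C(=O)c2ccccc2C1=O
Why: Carbodiimide (Steglich-type) esterification of the acid with N-hydroxyphthalimide is the standard preparation of redox-active esters.

Step 7
Reactants: 10 1,1-bis[2,4,6-tris(methoxymethoxy)-3-(3-methylbut-2-en-1-yl)phenyl]ethene; 12 1,3-dioxoisoindolin-2-yl 5-methylhexanoate
Product: 13 1,1-bis[2,4,6-tris(methoxymethoxy)-3-(3-methylbut-2-en-1-yl)phenyl]-6-methylheptane
Conditions: 12 (2.0 equiv), Ru(bpy)3(PF6)2 (2 mol %), Hantzsch ester (2.5 equiv), degassed CH2Cl2/DMF, blue LEDs (450 nm), rt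
Reagents that add atoms: none
Why: Reductive quenching of photoexcited Ru(bpy)3(PF6)2 by Hantzsch ester gives a strong one-electron reductant that fragments ester 12 into phthalimide anion, CO2 and the primary 4-methylpentyl radical; this radical adds to the open CH2 terminus (C2) of 10, and the resulting diarylmethyl radical at C1 takes a hydrogen atom from Hantzsch ester (or is reduced and protonated) to give the bridging methine. The closest known reaction type is the photoredox decarboxylative Giese-type hydroalkylation of 1,1-diarylethylenes with N-acyloxyphthalimides. No ring is closed and no stereocentre is created, because C1 ends up bearing two identical aryl groups. The step needs anti-Markovnikov regioselectivity and chemoselectivity for the 1,1-diarylethylene over the two trisubstituted prenyl alkenes; both should follow from the benzylic stabilisation of the C1 radical, which the prenyl alkenes cannot offer, and from bond formation at the unhindered terminus one carbon away from the four ortho MOM ethers. The neutral room-temperature medium leaves the acetals untouched, and cyclisation of the C1 radical onto a prenyl group would need an impossible meta-bridged ring.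

Step 8
Reactants: 14 (R)-2-methylbutanoic acid
Product: 16 (R)-N-methoxy-N,2-dimethylbutanamide, via acyl imidazole 15 (not isolated)
Conditions: CDI (1.1 equiv), CH2Cl2, 0 °C → rt; MeNHOMe·HCl (1.3 equiv), rt
Reagents that add atoms: N,O-dimethylhydroxylamine hydrochloride, CNOC.Cl; 1,1'-carbonyldiimidazole, O=C(n1ccnc1)n1ccnc1 (its imidazole stays only in intermediate 15)
Why: CDI activation to the acyl imidazole and aminolysis by N,O-dimethylhydroxylamine (Weinreb amide formation) runs without strong base or an acid chloride, so the α-stereocentre of 14 is carried over unchanged.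

Step 9
Reactants: 13 1,1-bis[2,4,6-tris(methoxymethoxy)-3-(3-methylbut-2-en-1-yl)phenyl]-6-methylheptane; 16 (R)-N-methoxy-N,2-dimethylbutanamide
Product: 18 (2R,2'R)-1,1'-{(6-methylheptane-1,1-diyl)bis[2,4,6-tris(methoxymethoxy)-5-(3-methylbut-2-en-1-yl)-3,1-phenylene]}bis(2-methylbutan-1-one), via dilithio arene 17 (not isolated)
Conditions: n-BuLi (2.5 equiv), THF, 0 °C; 16 (3.0 equiv), −78 → 0 °C; sat. aq. NH4Cl, 0 °C
Reagents that add atoms: none
Why: Twofold directed ortho-metalation at the single CH left on each ring (each flanked by two MOM ethers) followed by Weinreb ketone synthesis should give the diketone, because the chelated tetrahedral adducts neither over-add nor enolise before the cold quench, so both (R) centres come intact from 16.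

Step 10
Reactants: 18 hexa-MOM diketone
Product: 19 (2R,2'R)-1,1'-{(6-methylheptane-1,1-diyl)bis[2,4,6-trihydroxy-5-(3-methylbut-2-en-1-yl)-3,1-phenylene]}bis(2-methylbutan-1-one)
Conditions: HCl (3 M aq.)/MeOH, rt, Ar
Reagents that add atoms: none
Why: Acid-catalysed methanolysis of the six aryl MOM acetals (transacetalisation to dimethoxymethane) at room temperature is the usual unmasking of prenylated acylphloroglucinols, mild enough to leave the prenyl alkenes and the α-stereocentres of the hydrogen-bonded aryl ketones unchanged.

**Compound list**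

1 | phloroglucinol (benzene-1,3,5-triol) | Oc1cc(O)cc(O)c1 | starting material
2 | 1,3,5-tris(methoxymethoxy)benzene | COCOc1cc(OCOC)cc(OCOC)c1 | intermediate
3 | prenyl bromide (1-bromo-3-methylbut-2-ene) | CC(C)=CCBr | starting material
4 | [2,4,6-tris(methoxymethoxy)phenyl]lithium (formed in situ) | [Li]c1c(OCOC)cc(OCOC)cc1OCOC | intermediate
5 | 1,3,5-tris(methoxymethoxy)-2-(3-methylbut-2-en-1-yl)benzene | CC(C)=CCc1c(OCOC)cc(OCOC)cc1OCOC | intermediate
6 | [2,4,6-tris(methoxymethoxy)-3-(3-methylbut-2-en-1-yl)phenyl]lithium (formed in situ) | [Li]c1c(OCOC)cc(OCOC)c(CC=C(C)C)c1OCOC | intermediate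
7 | 2,4,6-tris(methoxymethoxy)-3-(3-methylbut-2-en-1-yl)benzaldehyde (formed in situ) | O=Cc1c(OCOC)cc(OCOC)c(CC=C(C)C)c1OCOC | intermediate
8 | bis[2,4,6-tris(methoxymethoxy)-3-(3-methylbut-2-en-1-yl)phenyl]methanol | OC(c1c(OCOC)cc(OCOC)c(CC=C(C)C)c1OCOC)c1c(OCOC)cc(OCOC)c(CC=C(C)C)c1OCOC | intermediate
9 | bis[2,4,6-tris(methoxymethoxy)-3-(3-methylbut-2-en-1-yl)phenyl]methanone | O=C(c1c(OCOC)cc(OCOC)c(CC=C(C)C)c1OCOC)c1c(OCOC)cc(OCOC)c(CC=C(C)C)c1OCOC | intermediate
10 | 1,1-bis[2,4,6-tris(methoxymethoxy)-3-(3-methylbut-2-en-1-yl)phenyl]ethene | C=C(c1c(OCOC)cc(OCOC)c(CC=C(C)C)c1OCOC)c1c(OCOC)cc(OCOC)c(CC=C(C)C)c1OCOC | intermediate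
11 | 5-methylhexanoic acid | CC(C)CCCC(=O)O | starting material
12 | 1,3-dioxoisoindolin-2-yl 5-methylhexanoate | CC(C)CCCC(=O)ON1C(=O)c2ccccc2C1=O | intermediate
13 | 1,1-bis[2,4,6-tris(methoxymethoxy)-3-(3-methylbut-2-en-1-yl)phenyl]-6-methylheptane | CC(C)CCCCC(c1c(OCOC)cc(OCOC)c(CC=C(C)C)c1OCOC)c1c(OCOC)cc(OCOC)c(CC=C(C)C)c1OCOC | intermediate
14 | (R)-2-methylbutanoic acid | CC[C@@H](C)C(=O)O | starting material
15 | (R)-1-(1H-imidazol-1-yl)-2-methylbutan-1-one (formed in situ) | CC[C@@H](C)C(=O)n1ccnc1 | intermediate
16 | (R)-N-methoxy-N,2-dimethylbutanamide | CC[C@@H](C)C(=O)N(C)OC | intermediate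
17 | 1,1-bis[3-lithio-2,4,6-tris(methoxymethoxy)-5-(3-methylbut-2-en-1-yl)phenyl]-6-methylheptane (formed in situ) | CC(C)CCCCC(c1c(OCOC)c([Li])c(OCOC)c(CC=C(C)C)c1OCOC)c1c(OCOC)c([Li])c(OCOC)c(CC=C(C)C)c1OCOC | intermediate
18 | (2R,2'R)-1,1'-{(6-methylheptane-1,1-diyl)bis[2,4,6-tris(methoxymethoxy)-5-(3-methylbut-2-en-1-yl)-3,1-phenylene]}bis(2-methylbutan-1-one) | CC[C@@H](C)C(=O)c1c(OCOC)c(CC=C(C)C)c(OCOC)c(C(CCCCC(C)C)c2c(OCOC)c(CC=C(C)C)c(OCOC)c(C(=O)[C@H](C)CC)c2OCOC)c1OCOC | intermediate
19 | (2R,2'R)-1,1'-{(6-methylheptane-1,1-diyl)bis[2,4,6-trihydroxy-5-(3-methylbut-2-en-1-yl)-3,1-phenylene]}bis(2-methylbutan-1-one), CNP0245910.1 | CC[C@@H](C)C(=O)c1c(O)c(CC=C(C)C)c(O)c(C(CCCCC(C)C)c2c(O)c(CC=C(C)C)c(O)c(C(=O)[C@H](C)CC)c2O)c1O | target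

**Count**

Total steps: 10. Longest linear sequence: 8 steps (steps 1, 2, 3, 4, 5, 7, 9, 10 from phloroglucinol); steps 6 and 8 are one-step side branches.

**Steps most likely to fail**

1. Step 7. The nucleophilic primary radical may add too slowly to the electron-rich, twisted diarylethylene, so that hydrogen transfer from Hantzsch ester to the radical wins and the alkene is returned unchanged. The fallback builds the same C2–C3 bond by two-electron chemistry. Setting out from 10, hydroboration with 9-BBN-H in THF (boron to the CH2 terminus, the trisubstituted prenyl alkenes reacting far more slowly) should give 9-{2,2-bis[2,4,6-tris(methoxymethoxy)-3-(3-methylbut-2-en-1-yl)phenyl]ethyl}-9-borabicyclo[3.3.1]nonane F1. Without isolation this is coupled with commercial 1-bromo-4-methylpentane (CC(C)CCCBr) under alkyl–alkyl Suzuki–Miyaura conditions (Pd(OAc)2, PCy3, K3PO4·H2O, THF, rt), coming back to the route at 13.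

2. Step 9. The aryllithium sites, each flanked by two MOM ethers, may act as bases toward the α-branched Weinreb amide instead of adding to it. Acylation would then stall and the unreacted amide would lose configurational integrity. The fallback changes electrophile and oxidation level. Amide 16 is reduced with LiAlH4 (THF, −78 → 0 °C) to (R)-2-methylbutanal F2, which is used at once as a cold solution. Setting out from the dilithio arene 17, addition of this much more electrophilic aldehyde at −78 °C should give the bis(carbinol) F3, whose carbinol epimers are of no consequence. Oxidation with Dess–Martin periodinane/NaHCO3 in CH2Cl2 comes back to the route at 18.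

3. Step 10. Under Brønsted acid the freed phenols may add across the neighbouring prenyl double bonds (chroman formation), and long exposure needed to clear all six acetals may erode the α-stereocentres. The fallback exchanges the protecting groups under non-protic conditions. Setting out from 18, TMSOTf/2,2'-bipyridyl in CH3CN (0 °C → rt) should convert the aryl MOM ethers into the hexakis(trimethylsilyl) ether F4. Water added to the same flask at rt then hydrolyses the silyl ethers under neutral conditions, arriving at 19.

**Further compounds**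

F1 | step 7 | 9-{2,2-bis[2,4,6-tris(methoxymethoxy)-3-(3-methylbut-2-en-1-yl)phenyl]ethyl}-9-borabicyclo[3.3.1]nonane | C1CC2CCCC(C1)B2CC(c1c(OCOC)cc(OCOC)c(CC=C(C)C)c1OCOC)c1c(OCOC)cc(OCOC)c(CC=C(C)C)c1OCOC
F2 | step 9 | (R)-2-methylbutanal | CC[C@@H](C)C=O
F3 | step 9 | (2R,2'R)-1,1'-{(6-methylheptane-1,1-diyl)bis[2,4,6-tris(methoxymethoxy)-5-(3-methylbut-2-en-1-yl)-3,1-phenylene]}bis(2-methylbutan-1-ol), mixture of carbinol epimers | CC[C@@H](C)C(O)c1c(OCOC)c(CC=C(C)C)c(OCOC)c(C(CCCCC(C)C)c2c(OCOC)c(CC=C(C)C)c(OCOC)c(C(O)[C@H](C)CC)c2OCOC)c1OCOC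
F4 | step 10 | hexakis(trimethylsilyl) ether of 19 | CC[C@@H](C)C(=O)c1c(O[Si](C)(C)C)c(CC=C(C)C)c(O[Si](C)(C)C)c(C(CCCCC(C)C)c2c(O[Si](C)(C)C)c(CC=C(C)C)c(O[Si](C)(C)C)c(C(=O)[C@H](C)CC)c2O[Si](C)(C)C)c1O[Si](C)(C)C
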